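The pitfall here is to book target as safe the moment it forms: free enzyme, the form that starts each cycle, also turns target into its isomer and back.

| flask | starting material | second substrate | free enzyme | time | remark |
|---|---|---|---|---|---|
| south-west | 0.075 M | 0.0825 M | 23 µM | 25 min | a closed flask charged with all of it at once and left for 25 min |
| south-east | 0.075 M | 0.0825 M (fed, over 20.0 min) | 23 µM | 25 min | a stirred flask in which second substrate is dosed at a steady rate over 20.0 min without added volume, worked up at 25 min |
| north-west | 0.075 M | 0.0825 M | 23 µM |  | a single well-mixed tank run continuously and read at steady state, 25 min in it on average |
| west | 0.075 M | 0.0825 M | 23 µM |  | one stirred flow tank at steady state, fed with the mixture as stated, mean residence time 125 min |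

    starting material + free enzyme ⇌ first complex (K1 = 130 M⁻¹, k1 = 560 M⁻¹ s⁻¹)
    second substrate + loaded enzyme ⇌ second complex (K2 = 4.9 M⁻¹, k2 = 15000 M⁻¹ s⁻¹)
    starting material + first product → side product (k3 = 0.017 M⁻¹ s⁻¹)
    first complex → loaded enzyme + first product (k4 = 190 s⁻¹)
    target + free enzyme ⇌ isomer of the product + free enzyme, rate k5*[free enzyme]*[target] forward; the back reaction follows from the equilibrium constant (K5 = 2.5, k5 = 33 M⁻¹ s⁻¹)
    second complex → free enzyme + target (k6 = 27 s⁻¹)

- the stated concentrations are those of everything mixed, before any reaction; amounts are the same in each set-up
- the feed brings no volume worth counting
- run time (south-west): 25 min

- the set-up with the highest amount of target at the outlet or at the end, in percent of the starting material put in ("none" if the first two lie within 2 percentage points) (south-west / south-east / north-west / west / none)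
- amount of target at the outlet or at the end, in percent of the starting material put in, south-west
- amount of target at the outlet or at the end, in percent of the starting material put in, south-east
- amount of target at the outlet or at the end, in percent of the starting material put in, north-west
- amount of target at the outlet or at the end, in percent of the starting material put in, west

We begin with the balance of the enzyme, the reagent charged in the smallest amount: free enzyme, loaded enzyme and the two complexes add up to its whole charge. If all of it stood free, target and isomer would relax towards equilibrium in one scrambling time, the inverse of k5 times the enzyme charge times (one plus the inverse of K5), 15.7 min. At equilibrium target keeps a floor of 28.6% of the pair.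

For a tank at steady state, the balance of target gives its share of the pair:

share = floor + (whole − floor) / (one + free share of enzyme × mean stay / scrambling time)

West, first estimate, with all enzyme free: the stay is 7.97 scrambling times, so the share is 36.5%.

The weak link is that free share. If the whole starting material, the limiting reagent, passes through the cycle, each enzyme must finish a cycle every 2.30 s. Second substrate cannot fall below 9.09% of its charge, so the enzyme spends at most 1.06 s of that outside the free form:

free share at least 54.0%, so target at most 42.0% of the pair in west

North-west, with a stay of 1.59 scrambling times, keeps at least 56.1% of its pair, more than west. We therefore expect west's share of the pair to stand below north-west's, and west's target to stay under 42.0% of the charge. The two flasks that change with time we leave unreckoned.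

The forecast names south-east as best, with 51.5% in south-west, 68.5% in south-east, 55.6% in north-west and 34.4% in west, on the ground that “dosing keeps enzyme loaded and free enzyme low”.

The simulation gives 51.5%, 68.6%, 55.7% and 34.4% in that order, so south-east leads and the forecast holds. West, with its 7.97 scrambling times against 1.59 for north-west, reads the lowest target. After 250 min, which is 15.9 scrambling times, south-west reads 24.8%, and south-east, ahead by 17 percentage points at 25 min, falls below it to 23.7%.

The numbers of this flask stand for no real mixture; the rest is arithmetic.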